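(The earlier runs and the new flask are calculated for an exercise, and the scatter is random.)

Start with the solid.

| flask | solid substrate | first nucleophile | second nucleophile | remark | time |
|---|---|---|---|---|---|
| elm | 0.088 M | 2 equiv | 1.1 equiv | the very flask that is asked about, followed so far |  |
| larch | 0.088 M | 2 equiv | 0.55 equiv | run made earlier |  |
| flask | 0.088 M | 2.00 equiv | 1.10 equiv |  | 15 min |

| run | time / min | target / % | starting material / % |
|---|---|---|---|
| elm | 0.417 | 0.1 | 1.4 |
| elm | 1.00 | 2.1 | 4.0 |
| elm | 2.00 | 0.7 | 5.3 |
| elm | 3.00 | 1.5 | 9.5 |
| elm | 5.00 | 2.9 | 12.8 |
| elm | 6.00 | 0.8 | 15.1 |
| elm | 8.00 | 1.6 | 17.6 |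
| larch | 0.333 | 0 | 0.1 |
| larch | 1.00 | 0.3 | 2.7 |
| larch | 1.50 | 0.2 | 4.7 |
| larch | 2.50 | 0.1 | 8.4 |
| larch | 4.00 | 0.1 | 10.6 |
| larch | 5.00 | 1.3 | 12.4 |
| larch | 6.00 | 1.3 | 13.8 |

(readings scatter by 1 percentage point)

* target at 15 min, in percent of the solid substrate charged
* concentration of starting material in solution at 8.0 min, in percent of saturation
* the change that raises the amount of target at 15 min, in percent of the solid substrate charged most ("none" if none brings more than 2 percentage points) (epsilon / beta / gamma / theta / none)
* amount of target at 15 min, in percent of the solid substrate charged, after beta

- epsilon: doubling the solubility of the solid substrate, all else as stated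
- beta: doubling the dissolution coefficient of the solid substrate, all else as stated
- gamma: doubling the amount of first nucleophile, all else as stated
- theta: doubling the amount of second nucleophile, all else as stated

- solid substrate is a solid; its amount is given per volume of the solution
- at the start none of the solid substrate is in solution
- starting material is what solid substrate becomes in solution
- starting material means what is dissolved; the solid is not counted in it

At 3.00 min the elm run holds 9.5% dissolved, a pace of 0.0317 min⁻¹ as a fraction of the charge. The larch run, on half the second nucleophile, gives 0.0336 min⁻¹ from its reading at 2.50 min, so I take this pace as the solid's own. Now I fold pace and time together: N = 0.475, the dissolving number, which is the asked time divided by the time the whole charge takes at the opening pace, a Damköhler number of dissolving. If the opening pace held, the whole charge would have dissolved at N = 1, which lies at 31.6 min, and that is the crossing at which control can pass from the solid. Elm at 15 min stands before that crossing, so I expect solid still in the flask.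

But one number isn't enough, since N counts what enters solution, not what becomes target. At 8.00 min elm reads 1.6% of target beside 17.6% of starting material. If starting material grows with time and target with its time integral, target goes with the square of time, and I commit to 5.62%. The bend in starting material could be saturation or consumption, so I give no percent of saturation. I take dissolving to go with the gap s − c(starting material), where s is the solubility. Doubling s gives 2s − c, doubling the coefficient gives 2s − 2c, so I put epsilon above beta. At 5.00 min elm reads 2.9% of target and larch 1.3%, but at 6.00 min elm reads 0.8% and larch 1.3%, so within a scatter of 1 percentage point I read no hold of the second nucleophile on target. Both runs charge 2 equiv of first nucleophile, so gamma stays unread, and I choose epsilon.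

The forecast gives 6%, 68%, theta and 8%, with the words “Little appears consumed”.

The flask gives 5.56%, 29.9% of saturation, epsilon as best with 5.4 points (theta −0.22 points), and 9.13% after beta.

    starting material ⇌ intermediate (K = 0.0380, k = 0.00170 s⁻¹)
    first nucleophile + intermediate → target (k = 0.0830 L mol⁻¹ s⁻¹)
    second nucleophile + intermediate → other capture product (k = 0.0210 L mol⁻¹ s⁻¹)
    solid substrate ⇌ starting material, rate k4*(cs4 - [starting material]) while solid is left; crystals form when [starting material] > cs4 (solubility = 0.0530 M, k = 8.50 × 10⁻⁴ s⁻¹)

In elm at 15.0 min, N stands against 33.9% of the charge gone from the solid, which remains at 66.1%. The same flask read at 40 min lies past the crossing, with N = 1.27, and the square of time gives 40.0% of target. It holds 24.8% of target and 37.9% of starting material, and its solid substrate still stands at 32.5%.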